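Charge the flasks and read them at 15 h: you asked for a quick number, so I count half-lives and fit nothing.

| flask | X | J | remark | time |
|---|---|---|---|---|
| north | 0.058 M | 0.75 equiv | run made earlier |  |
| north-east | 0.058 M | 1.3 equiv | run made earlier |  |
| red | 0.058 M | 0.800 equiv |  | 15 h |
| green | 0.058 M | 1.00 equiv |  | 15 h |
| ochre | 0.058 M | 1.40 equiv |  | 15 h |

| run | time / h | X / % | E / % |
|---|---|---|---|
| north | 2.50 | 67.6 | 13.4 |
| north | 5.00 | 49.4 | 18.0 |
| north | 8.00 | 36.8 | 20.6 |
| north | 10.0 | 30.3 | 22.6 |
| north-east | 0.833 | 82.9 | 10.0 |
| north-east | 2.00 | 64.1 | 19.2 |
| north-east | 5.00 | 39.3 | 29.1 |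
| north-east | 10.0 | 22.4 | 33.4 |

(readings scatter by 0.5 percentage points)

- part of the X that has reacted at the end, red
- part of the X that has reacted at the end, green
- part of the X that has reacted at the end, ochre
- what raising the equivalents of J from its lowest to its highest value here does to the part of the X that has reacted (changes below 5 percentage points count as none) (it rises / it falls / no change)

- candidate steps: X <-> Z; X + J -> D + E; E <-> G; J + D <-> Q
- what has gone from X into another species counts as reacted, even if it can come back

Between its last two readings the north run loses X at a pace that would halve it in 7.13 h. Call this the late half-life of X: the time X needs to halve at the pace of a run's last two readings, treating the decay as pseudo-first-order. The north-east run gives 6.16 h.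

From its last reading to 15 h, north has 0.701 half-lives to go, which takes X to 18.6% of the charge, so 81.4% has reacted. North-east has 0.811 to go, which leaves 12.8% and gives 87.2% reacted. I take these as my figures for red and ochre, whose J lies next to those runs, with green between them. The gap of 5.8 percentage points is more than the 5 points that counts as a change. But north's first reading gives a half-life of 4.43 h, shorter than the late one, so the pace is still slowing and I treat both figures as upper ones.

Your forecast says 79.8%, 82.2% and 85.5%, with the caution “J still raises conversion, though this is borderline”. My figures sit above yours.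

The flasks give 77.4%, 80.5% and 85.9%. On the trend they answer it rises, by 8.5 points, so your forecast stands right.

    X ⇌ Z (K = 2.90, k = 2.50 × 10⁻⁵ s⁻¹)
    X + J → D + E (k = 5.70 × 10⁻⁴ M⁻¹ s⁻¹)
    E ⇌ G (K = 0.320, k = 3.10 × 10⁻⁵ s⁻¹)
    J + D ⇌ Q, settled at all times (K = 58000 M⁻¹)

Red has not come to rest at 15.0 h, but the count no longer describes it. From there to 150 h is 18.9 late half-lives, which would leave hardly any X. Yet with red left ten times as long, X goes from 22.6% to 15.1%, lifting the part reacted from 77.4% to 84.9%, while free J falls from 20.4% to 0.729% of its charge. Ochre, counted with 6.16 h, has 21.9 half-lives ahead of it over the same stretch. Left ten times as long, ochre's X goes from 14.1% to 7.78%, and its part reacted from 85.9% to 92.2%.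

The numbers in the tables were generated by integration from invented constants; the scatter is artificial.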